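**Plan**
1. Ring B of the target (C5–C10) is a hexasubstituted catechol frozen in a keto form: C7 is a ketone, C6 an enol, and the only sp3 ring atom, methyl-bearing C10, lies para to the C7 oxygen and is tied to C5 through C1–C2–C3(=O)–C4(Me2) of ring A. The first cut is therefore C1–C10, back to the aromatic catechol vinyl ketone 33.
2. Further cuts: the C9–CH2 aryl–alkyl bond (joins the halves), C2–C3 (vinyl addition) and C4–C5 (aromatic Claisen) in the west; O1′–C2′ with C5a′–C6′ (one diepoxide cascade), C8′–C9′ and the C7′ methyl carbon in the east.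
3. Forward: arene 15 from 2,4-dimethylphenol; eastern chain from geranyl bromide and methyl acetoacetate, with oxepane and cyclohexane closed in one operation; sp3–sp2 coupling; double oxidation; catechol release; ring A closed last.
4. Stereochemistry: C9a′/C5a′ from Shi epoxidation and anti epoxide opening, C6′ from the Z-allylsilane in a chair transition state, C7′ from hydrogenation anti to the angular methyl, C10 from a chiral bifunctional catalyst.

Key step: step 21

Remark: locants C1–C10 are those of the western bicycle of the target and primed locants those of the eastern 1-benzoxepine; 15 and 31 are carried as C3 epimers, and the C3′ carbinol is likewise transient, because both centres become ketones in step 19.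

**Western arene**

Step 1
Reactants: 1 2,4-dimethylphenol
Product: 2 1-(methoxymethoxy)-2,4-dimethylbenzene
Conditions: NaH, THF/DMF, 0 °C; MOMCl, 0 °C → rt
Reagents that add atoms: chloromethyl methyl ether (MOMCl), COCCl
Why: Williamson-type O-alkylation of the sodium phenoxide protects the future C7 oxygen as the acetal that directs the metalation of step 2.

Step 2
Reactants: 2 1-(methoxymethoxy)-2,4-dimethylbenzene
Product: 5 2-(methoxymethoxy)-3,5-dimethylphenol, via aryllithium 3 (not isolated), via dimethyl arylboronate 4 (not isolated)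
Conditions: n-BuLi, TMEDA, Et2O, 0 °C → rt; B(OMe)3, −78 °C → rt; then 30% H2O2, aq NaOH, 0 °C
Reagents that add atoms: hydrogen peroxide, OO
Why: Directed ortho-metalation at the only ring hydrogen next to the OMOM group, then borylation and peroxide oxidation, should install the future C6 oxygen as a free phenol that is distinct from the C7 oxygen.

Step 3
Reactants: 5 2-(methoxymethoxy)-3,5-dimethylphenol
Product: 6 4-bromo-2-(methoxymethoxy)-3,5-dimethylphenol
Conditions: NBS (1.0 equiv), MeCN, −20 → 0 °C
Reagents that add atoms: N-bromosuccinimide, O=C1CCC(=O)N1Br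
Why: Electrophilic aromatic bromination is expected para to the free hydroxyl, as with 3,5-xylenol, which places the halogen on the future C9 and blocks the para position before the sigmatropic step.

Step 4
Reactants: 6 4-bromo-2-(methoxymethoxy)-3,5-dimethylphenol; 7 prenyl bromide (1-bromo-3-methylbut-2-ene)
Product: 8 4-bromo-2-(methoxymethoxy)-3,5-dimethyl-1-[(3-methylbut-2-en-1-yl)oxy]benzene
Conditions: K2CO3, acetone, reflux
Reagents that add atoms: none
Why: Williamson ether synthesis on the phenoxide with the primary allylic bromide gives the aryl prenyl ether needed for the Claisen step.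

Step 5
Reactants: 8 4-bromo-2-(methoxymethoxy)-3,5-dimethyl-1-[(3-methylbut-2-en-1-yl)oxy]benzene
Product: 10 4-bromo-2-(methoxymethoxy)-3,5-dimethyl-6-(2-methylbut-3-en-2-yl)phenol, via ortho-dienone 9 (not isolated)
Conditions: Eu(fod)3 [fod = 6,6,7,7,8,8,8-heptafluoro-2,2-dimethyloctane-3,5-dionate] (10 mol%), CHCl3, 80 °C, sealed tube
Reagents that add atoms: none
Why: The aromatic Claisen ([3,3]) rearrangement can end only at the one free ortho carbon (future C5) because the para carbon carries bromine, and tautomerisation of the dienone then gives the aryl–CMe2 bond (C4–C5), with the chelating europium Lewis acid keeping the temperature below that of the abnormal Claisen pathway.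

Step 6
Reactants: 10 4-bromo-2-(methoxymethoxy)-3,5-dimethyl-6-(2-methylbut-3-en-2-yl)phenol
Product: 11 1-bromo-3,4-bis(methoxymethoxy)-2,6-dimethyl-5-(2-methylbut-3-en-2-yl)benzene
Conditions: NaH, DMF, 0 °C; MOMCl, 0 °C → rt
Reagents that add atoms: chloromethyl methyl ether (MOMCl), COCCl
Why: O-alkylation of the hindered sodium phenoxide with the small, reactive chloromethyl ether (Williamson-type) gives the bis-MOM catechol, which is stable to the organometallic and oxidative steps that follow.

Step 7
Reactants: 11 1-bromo-3,4-bis(methoxymethoxy)-2,6-dimethyl-5-(2-methylbut-3-en-2-yl)benzene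
Product: 13 2-[3-bromo-5,6-bis(methoxymethoxy)-2,4-dimethylphenyl]-2-methylpropanal, via vicinal diol 12 (not isolated)
Conditions: OsO4 (2 mol%), NaIO4, 2,6-lutidine, dioxane/H2O, rt
Reagents that add atoms: sodium periodate, [Na+].[O-]I(=O)(=O)=O (oxygen delivered through catalytic osmium tetroxide, O=[Os](=O)(=O)=O)
Why: Lemieux–Johnson dihydroxylation and periodate cleavage of the monosubstituted alkene give the non-enolisable neopentyl aldehyde without touching the fully substituted, electron-rich arene.

Step 8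
Reactants: 13 2-[3-bromo-5,6-bis(methoxymethoxy)-2,4-dimethylphenyl]-2-methylpropanal; 14 vinylmagnesium bromide
Product: 15 4-[3-bromo-5,6-bis(methoxymethoxy)-2,4-dimethylphenyl]-4-methylpent-1-en-3-ol (racemic at C3)
Conditions: THF, −78 → 0 °C; aq NH4Cl
Reagents that add atoms: none
Why: Grignard 1,2-addition to the aldehyde forms C2–C3 and stores the future vinyl ketone as an allylic alcohol, the aryl bromide being inert at this temperature.

**Eastern bicycle**

Step 9
Reactants: 16 methyl acetoacetate; 17 geranyl bromide [(2E)-1-bromo-3,7-dimethylocta-2,6-diene]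
Product: 19 methyl (6E)-7,11-dimethyl-3-oxododeca-6,10-dienoate, via acetoacetate dianion 18 (not isolated)
Conditions: NaH, THF, 0 °C; n-BuLi, 0 °C; then 17, 0 °C → rt; 1 M HCl
Reagents that add atoms: none
Why: SN2 γ-alkylation of the acetoacetate dianion by the allylic bromide joins C8′ to C9′ and leaves the β-keto ester for the next step.

Step 10
Reactants: 19 methyl (6E)-7,11-dimethyl-3-oxododeca-6,10-dienoate
Product: 20 methyl (2Z,6E)-3-[(diethoxyphosphoryl)oxy]-7,11-dimethyldodeca-2,6,10-trienoate
Conditions: NaH, Et2O, 0 °C; ClP(O)(OEt)2, 0 °C → rt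
Reagents that add atoms: diethyl chlorophosphate, CCOP(=O)(Cl)OCC
Why: O-phosphorylation of the chelated sodium enolate (enol phosphate formation) should give the Z isomer, which fixes the alkene geometry that later sets C6′.

Step 11
Reactants: 20 methyl (2Z,6E)-3-[(diethoxyphosphoryl)oxy]-7,11-dimethyldodeca-2,6,10-trienoate; 21 (trimethylsilyl)methylmagnesium chloride
Product: 22 methyl (2Z,6E)-7,11-dimethyl-3-[(trimethylsilyl)methyl]dodeca-2,6,10-trienoate
Conditions: Ni(acac)2 (5 mol%), THF, 0 °C → rt
Reagents that add atoms: none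
Why: Nickel-catalysed Kumada-type coupling of the enol phosphate proceeds with retention of geometry and gives the Z-allylsilane, whose CH2 becomes the C7′ methyl carbon.

Step 12
Reactants: 22 methyl (2Z,6E)-7,11-dimethyl-3-[(trimethylsilyl)methyl]dodeca-2,6,10-trienoate
Product: 23 methyl (2Z)-5-[(2R,3R)-3-{2-[(2R)-3,3-dimethyloxiran-2-yl]ethyl}-3-methyloxiran-2-yl]-3-[(trimethylsilyl)methyl]pent-2-enoate
Conditions: D-fructose-derived Shi ketone (0.6 equiv), Oxone (2KHSO5·KHSO4·K2SO4), K2CO3, Bu4NHSO4, MeCN/CH2(OMe)2, aq Na2B4O7–Na2EDTA, 0 °C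
Reagents that add atoms: Oxone (potassium peroxymonosulfate), [K+].[O-]S(=O)(=O)OO
Why: Shi asymmetric epoxidation (chiral dioxirane) should epoxidise only the two electron-rich trisubstituted alkenes, with the R,R sense that this ketone gives for trans and trisubstituted olefins (future C9a′ and C5a′), while the ester-conjugated allylsilane alkene is too electron-poor to react.

Step 13
Reactants: 23 methyl (2Z)-5-[(2R,3R)-3-{2-[(2R)-3,3-dimethyloxiran-2-yl]ethyl}-3-methyloxiran-2-yl]-3-[(trimethylsilyl)methyl]pent-2-enoate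
Product: 25 methyl (3R,5aR,6S,9aR)-3-hydroxy-2,2,5a-trimethyl-7-methylidenedecahydro-1-benzoxepine-6-carboxylate, via trimethylsilyl ether 24 (not isolated)
Conditions: TMSOTf (1.1 equiv), 2,6-di-tert-butyl-4-methylpyridine, CH2Cl2, −78 °C; then MeOH, citric acid (cat.), 0 °C
Reagents that add atoms: none
Why: In this silyl-triflate-promoted tandem oxa-/carbacyclisation the silylated terminal epoxide is opened at its tertiary carbon (C2′) by the oxygen of the internal epoxide to close the oxepane, the resulting epoxonium ion is opened at C5a′ with inversion by the allylsilane carbon C6′ through a chair transition state with the ester equatorial (trans ring fusion from the epoxide, C6′ from the Z geometry), loss of the silyl group leaves the C7′ exocyclic methylene, and methanolysis removes the silyl ether.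

Step 14
Reactants: 25 methyl (3R,5aR,6S,9aR)-3-hydroxy-2,2,5a-trimethyl-7-methylidenedecahydro-1-benzoxepine-6-carboxylate
Product: 26 methyl (3R,5aR,6S,7S,9aR)-3-hydroxy-2,2,5a,7-tetramethyldecahydro-1-benzoxepine-6-carboxylate
Conditions: H2 (1 atm), PtO2, EtOAc, rt
Reagents that add atoms: none
Why: Heterogeneous catalytic hydrogenation should deliver hydrogen to the exocyclic methylene from the face of H6′, opposite the axial C5a′ methyl, so that the C7′ methyl ends cis to the angular methyl and to the C6′ substituent.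

Step 15
Reactants: 26 methyl (3R,5aR,6S,7S,9aR)-3-hydroxy-2,2,5a,7-tetramethyldecahydro-1-benzoxepine-6-carboxylate
Product: 27 (3R,5aR,6S,7S,9aR)-6-(hydroxymethyl)-2,2,5a,7-tetramethyldecahydro-1-benzoxepin-3-ol
Conditions: LiAlH4, THF, 0 → 40 °C; H2O, aq NaOH
Reagents that add atoms: none
Why: Hydride reduction of the hindered ester with LiAlH4 gives the primary alcohol without affecting any stereocentre.

Step 16
Reactants: 27 (3R,5aR,6S,7S,9aR)-6-(hydroxymethyl)-2,2,5a,7-tetramethyldecahydro-1-benzoxepin-3-ol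
Product: 28 (3R,5aR,6S,7S,9aR)-3-hydroxy-2,2,5a,7-tetramethyldecahydro-1-benzoxepine-6-carbaldehyde
Conditions: TEMPO (10 mol%), PhI(OAc)2, CH2Cl2, rt
Reagents that add atoms: none
Why: Oxoammonium (TEMPO) oxidation is selective for the primary alcohol over the secondary C3′ carbinol, which is shielded by the adjacent quaternary C2′.

Step 17
Reactants: 28 (3R,5aR,6S,7S,9aR)-3-hydroxy-2,2,5a,7-tetramethyldecahydro-1-benzoxepine-6-carbaldehyde
Product: 29 (3R,5aR,6S,7S,9aR)-6-ethenyl-2,2,5a,7-tetramethyldecahydro-1-benzoxepin-3-ol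
Conditions: Ph3PCH3Br, KOt-Bu (3 equiv each), THF, 0 °C → rt
Reagents that add atoms: methyltriphenylphosphonium bromide, C[P+](c1ccccc1)(c1ccccc1)c1ccccc1.[Br-]
Why: Wittig methylenation of the aldehyde (excess ylide covers the free hydroxyl) gives the vinyl group, C6′ being already in its equatorial, thermodynamically preferred configuration.

**Union and end game**

Step 18
Reactants: 29 (3R,5aR,6S,7S,9aR)-6-ethenyl-2,2,5a,7-tetramethyldecahydro-1-benzoxepin-3-ol; 15 4-[3-bromo-5,6-bis(methoxymethoxy)-2,4-dimethylphenyl]-4-methylpent-1-en-3-ol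
Product: 31 4-[3-{2-[(3R,5aR,6S,7S,9aR)-3-hydroxy-2,2,5a,7-tetramethyldecahydro-1-benzoxepin-6-yl]ethyl}-5,6-bis(methoxymethoxy)-2,4-dimethylphenyl]-4-methylpent-1-en-3-ol (C3 epimers), via bis-boryl adduct 30 (not isolated)
Conditions: 9-BBN (2.4 equiv), THF, 0 → 50 °C; then degassed aq K3PO4, 15, Pd(OAc)2 (5 mol%), SPhos (10 mol%), THF/H2O, 65 °C
Reagents that add atoms: none
Why: Anti-Markovnikov hydroboration of the terminal alkene and sp3–sp2 Suzuki–Miyaura coupling form the C9–CH2 bond, the SPhos-ligated zerovalent palladium formed in situ being suited to the electron-rich bromide flanked by two methyls, and free hydroxyls are tolerated because the O–B bond is hydrolysed on work-up.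

Step 19
Reactants: 31 4-[3-{2-[(3R,5aR,6S,7S,9aR)-3-hydroxy-2,2,5a,7-tetramethyldecahydro-1-benzoxepin-6-yl]ethyl}-5,6-bis(methoxymethoxy)-2,4-dimethylphenyl]-4-methylpent-1-en-3-ol
Product: 32 4-[3-{2-[(5aR,6S,7S,9aR)-2,2,5a,7-tetramethyl-3-oxodecahydro-1-benzoxepin-6-yl]ethyl}-5,6-bis(methoxymethoxy)-2,4-dimethylphenyl]-4-methylpent-1-en-3-one
Conditions: Dess–Martin periodinane (3 equiv), NaHCO3, CH2Cl2, 0 °C → rt
Reagents that add atoms: none
Why: Dess–Martin oxidation converts both hindered secondary carbinols at once, giving the vinyl ketone (C3) and the oxepanone (C3′) and erasing the two uncontrolled centres.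

Step 20
Reactants: 32 4-[3-{2-[(5aR,6S,7S,9aR)-2,2,5a,7-tetramethyl-3-oxodecahydro-1-benzoxepin-6-yl]ethyl}-5,6-bis(methoxymethoxy)-2,4-dimethylphenyl]-4-methylpent-1-en-3-one
Product: 33 4-[3-{2-[(5aR,6S,7S,9aR)-2,2,5a,7-tetramethyl-3-oxodecahydro-1-benzoxepin-6-yl]ethyl}-5,6-dihydroxy-2,4-dimethylphenyl]-4-methylpent-1-en-3-one
Conditions: TFA/CH2Cl2 (1:4), trace H2O, 0 °C, Ar; pH 7 buffer work-up; used at once
Reagents that add atoms: none
Why: Acid hydrolysis of the two aryl methoxymethyl acetals frees the catechol, the arene having no open position for the released formaldehyde, and the base-free work-up is meant to keep the vinyl ketone from cyclising before the catalyst is present.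

Step 21
Reactants: 33 4-[3-{2-[(5aR,6S,7S,9aR)-2,2,5a,7-tetramethyl-3-oxodecahydro-1-benzoxepin-6-yl]ethyl}-5,6-dihydroxy-2,4-dimethylphenyl]-4-methylpent-1-en-3-one
Product: 34 (8aS)-5-hydroxy-4,4,7,8a-tetramethyl-8-{2-[(5aR,6S,7S,9aR)-2,2,5a,7-tetramethyl-3-oxodecahydro-1-benzoxepin-6-yl]ethyl}-1,2,4,8a-tetrahydronaphthalene-3,6-dione (CNP0302807.1)
Conditions: quinine- or quinidine-derived bifunctional thiourea [3,5-bis(trifluoromethyl)phenylthiourea of the 9-amino-9-deoxy-epi-alkaloid] (10 mol%), degassed toluene, −20 °C, Ar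
Reagents that add atoms: none
Why: Proposed new method: the quinuclidine nitrogen of the catalyst forms a hydrogen-bonded catecholate ion pair while the thiourea binds the enone carbonyl, and the carbon para to the C7 oxygen (C10, already carrying a methyl) adds to the terminal carbon C1 of the s-trans vinyl ketone, after which protonation of the C2 enolate leaves the C7 ketone and C6 enol of the target; the closest known reactions are base-mediated intramolecular para-alkylative dearomatisations of phenols and thiourea-catalysed dearomative Michael additions of naphthols. Ring A closes in a 6-endo-trig mode with C1 lying over one face of the arene. The only new stereocentre, C10, is remote from the eastern centres, so its face is chosen by the catalyst alone, and whichever of the quinine catalyst and its quinidine pseudoenantiomer favours the 10S (8aS) epimer is used. The step needs C-alkylation at C10 rather than at C6 or at oxygen: O6 could close only a seven-membered ring, C6 carries the second oxygen and is the poorer nucleophilic site, no other ring carbon can reach C1, and a reversible conjugate addition lets any kinetic mis-adduct return to 33. The loss of aromaticity is expected to be offset by the new C–C bond, by relief of the strain of a tert-alkyl group wedged between methyl and hydroxyl on a hexasubstituted ring, and by the conjugated, hydrogen-bonded diosphenol.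

**Compound list**

1 | 2,4-dimethylphenol | Cc1ccc(O)c(C)c1 | starting material
2 | 1-(methoxymethoxy)-2,4-dimethylbenzene | COCOc1ccc(C)cc1C | intermediate
3 | [2-(methoxymethoxy)-3,5-dimethylphenyl]lithium | COCOc1c(C)cc(C)cc1[Li] | intermediate (not isolated)
4 | dimethyl [2-(methoxymethoxy)-3,5-dimethylphenyl]boronate | COCOc1c(C)cc(C)cc1B(OC)OC | intermediate (not isolated)
5 | 2-(methoxymethoxy)-3,5-dimethylphenol | COCOc1c(C)cc(C)cc1O | intermediate
6 | 4-bromo-2-(methoxymethoxy)-3,5-dimethylphenol | COCOc1c(C)c(Br)c(C)cc1O | intermediate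
7 | prenyl bromide | CC(C)=CCBr | starting material
8 | 4-bromo-2-(methoxymethoxy)-3,5-dimethyl-1-[(3-methylbut-2-en-1-yl)oxy]benzene | COCOc1c(C)c(Br)c(C)cc1OCC=C(C)C | intermediate
9 | 4-bromo-2-(methoxymethoxy)-3,5-dimethyl-6-(2-methylbut-3-en-2-yl)cyclohexa-2,4-dien-1-one | COCOC1=C(C)C(Br)=C(C)C(C(C)(C)C=C)C1=O | intermediate (not isolated)
10 | 4-bromo-2-(methoxymethoxy)-3,5-dimethyl-6-(2-methylbut-3-en-2-yl)phenol | COCOc1c(C)c(Br)c(C)c(C(C)(C)C=C)c1O | intermediate
11 | 1-bromo-3,4-bis(methoxymethoxy)-2,6-dimethyl-5-(2-methylbut-3-en-2-yl)benzene | COCOc1c(C)c(Br)c(C)c(C(C)(C)C=C)c1OCOC | intermediate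
12 | 3-[3-bromo-5,6-bis(methoxymethoxy)-2,4-dimethylphenyl]-3-methylbutane-1,2-diol | COCOc1c(C)c(Br)c(C)c(C(C)(C)C(O)CO)c1OCOC | intermediate (not isolated)
13 | 2-[3-bromo-5,6-bis(methoxymethoxy)-2,4-dimethylphenyl]-2-methylpropanal | COCOc1c(C)c(Br)c(C)c(C(C)(C)C=O)c1OCOC | intermediate
14 | vinylmagnesium bromide | C=C[Mg]Br | starting material
15 | 4-[3-bromo-5,6-bis(methoxymethoxy)-2,4-dimethylphenyl]-4-methylpent-1-en-3-ol (racemic) | COCOc1c(C)c(Br)c(C)c(C(C)(C)C(O)C=C)c1OCOC | intermediate
16 | methyl acetoacetate | COC(=O)CC(C)=O | starting material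
17 | geranyl bromide | CC(C)=CCC/C(C)=C/CBr | starting material
18 | sodium lithium dianion of methyl acetoacetate | COC(=O)[CH-]C(=O)[CH2-].[Na+].[Li+] | intermediate (not isolated)
19 | methyl (6E)-7,11-dimethyl-3-oxododeca-6,10-dienoate | COC(=O)CC(=O)CC/C=C(\C)CCC=C(C)C | intermediate
20 | methyl (2Z,6E)-3-[(diethoxyphosphoryl)oxy]-7,11-dimethyldodeca-2,6,10-trienoate | COC(=O)/C=C(\OP(=O)(OCC)OCC)CC/C=C(\C)CCC=C(C)C | intermediate
21 | (trimethylsilyl)methylmagnesium chloride | C[Si](C)(C)C[Mg]Cl | starting material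
22 | methyl (2Z,6E)-7,11-dimethyl-3-[(trimethylsilyl)methyl]dodeca-2,6,10-trienoate | COC(=O)/C=C(\C[Si](C)(C)C)CC/C=C(\C)CCC=C(C)C | intermediate
23 | methyl (2Z)-5-[(2R,3R)-3-{2-[(2R)-3,3-dimethyloxiran-2-yl]ethyl}-3-methyloxiran-2-yl]-3-[(trimethylsilyl)methyl]pent-2-enoate | COC(=O)/C=C(\C[Si](C)(C)C)CC[C@H]1O[C@]1(C)CC[C@H]1OC1(C)C | intermediate
24 | methyl (3R,5aR,6S,9aR)-2,2,5a-trimethyl-7-methylidene-3-[(trimethylsilyl)oxy]decahydro-1-benzoxepine-6-carboxylate | COC(=O)[C@H]2C(=C)CC[C@H]3OC(C)(C)[C@H](O[Si](C)(C)C)CC[C@@]32C | intermediate (not isolated)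
25 | methyl (3R,5aR,6S,9aR)-3-hydroxy-2,2,5a-trimethyl-7-methylidenedecahydro-1-benzoxepine-6-carboxylate | COC(=O)[C@H]2C(=C)CC[C@H]3OC(C)(C)[C@H](O)CC[C@@]32C | intermediate
26 | methyl (3R,5aR,6S,7S,9aR)-3-hydroxy-2,2,5a,7-tetramethyldecahydro-1-benzoxepine-6-carboxylate | COC(=O)[C@H]2[C@@H](C)CC[C@H]3OC(C)(C)[C@H](O)CC[C@@]32C | intermediate
27 | (3R,5aR,6S,7S,9aR)-6-(hydroxymethyl)-2,2,5a,7-tetramethyldecahydro-1-benzoxepin-3-ol | OC[C@H]2[C@@H](C)CC[C@H]3OC(C)(C)[C@H](O)CC[C@@]32C | intermediate
28 | (3R,5aR,6S,7S,9aR)-3-hydroxy-2,2,5a,7-tetramethyldecahydro-1-benzoxepine-6-carbaldehyde | O=C[C@H]2[C@@H](C)CC[C@H]3OC(C)(C)[C@H](O)CC[C@@]32C | intermediate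
29 | (3R,5aR,6S,7S,9aR)-6-ethenyl-2,2,5a,7-tetramethyldecahydro-1-benzoxepin-3-ol | C=C[C@H]2[C@@H](C)CC[C@H]3OC(C)(C)[C@H](O)CC[C@@]32C | intermediate
30 | adduct of 29 with two 9-BBN units (B-alkyl at the former vinyl terminus, O-boryl at C3′) | B1(C4CCCC1CCC4)CC[C@H]2[C@@H](C)CC[C@H]3OC(C)(C)[C@H](OB5C6CCCC5CCC6)CC[C@@]32C | intermediate (not isolated)
31 | 4-[3-{2-[(3R,5aR,6S,7S,9aR)-3-hydroxy-2,2,5a,7-tetramethyldecahydro-1-benzoxepin-6-yl]ethyl}-5,6-bis(methoxymethoxy)-2,4-dimethylphenyl]-4-methylpent-1-en-3-ol (C3 epimers) | COCOc1c(C)c(CC[C@H]2[C@@H](C)CC[C@H]3OC(C)(C)[C@H](O)CC[C@@]32C)c(C)c(C(C)(C)C(O)C=C)c1OCOC | intermediate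
32 | 4-[3-{2-[(5aR,6S,7S,9aR)-2,2,5a,7-tetramethyl-3-oxodecahydro-1-benzoxepin-6-yl]ethyl}-5,6-bis(methoxymethoxy)-2,4-dimethylphenyl]-4-methylpent-1-en-3-one | COCOc1c(C)c(CC[C@H]2[C@@H](C)CC[C@H]3OC(C)(C)C(=O)CC[C@@]32C)c(C)c(C(C)(C)C(=O)C=C)c1OCOC | intermediate
33 | 4-[3-{2-[(5aR,6S,7S,9aR)-2,2,5a,7-tetramethyl-3-oxodecahydro-1-benzoxepin-6-yl]ethyl}-5,6-dihydroxy-2,4-dimethylphenyl]-4-methylpent-1-en-3-one | Cc1c(CC[C@H]2[C@@H](C)CC[C@H]3OC(C)(C)C(=O)CC[C@@]32C)c(C)c(C(C)(C)C(=O)C=C)c(O)c1O | intermediate
34 | (8aS)-5-hydroxy-4,4,7,8a-tetramethyl-8-{2-[(5aR,6S,7S,9aR)-2,2,5a,7-tetramethyl-3-oxodecahydro-1-benzoxepin-6-yl]ethyl}-1,2,4,8a-tetrahydronaphthalene-3,6-dione | CC1=C(CC[C@H]2[C@@H](C)CC[C@H]3OC(C)(C)C(=O)CC[C@@]32C)[C@]2(C)CCC(=O)C(C)(C)C2=C(O)C1=O | target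

Total step count: 21.
Longest linear sequence: 13 steps (steps 9–21, from methyl acetoacetate and geranyl bromide); the western branch is 12 steps (1–8, then 18–21).

**Steps most likely to fail**

Step 21. The ring closure may not hold against retro-Michael return to the aromatic catechol, or the catalyst may give a poor facial preference at C10. The fallback is an irreversible intramolecular phenoxide para-alkylation by a sulfonate, which is known chemistry. It sets out from 31. Hydroboration–oxidation of the vinyl group (9-BBN; NaOH, H2O2) gives the triol F1, and selective sulfonylation of the primary hydroxyl (TsCl, pyridine, 0 °C) gives the primary tosylate F2. TFA in CH2Cl2 then frees the catechol tosylate F3, and Cs2CO3 in degassed DMF closes ring A by SN2 attack of C10 on C1 (6-exo-tet) to give the dienone diol F4 as C10 epimers, which are separated. Dess–Martin oxidation of the C3 and C3′ carbinols of the 10S epimer rejoins the route at 34.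

Step 13. The internal epoxide may be activated ahead of the terminal one, so that the allylsilane closes the carbocycle before the oxepane exists, or the allylsilane may be lost by protodesilylation. The fallback stages the two ring closures. It sets out from 22. Shi epoxidation with one equivalent of oxidant, followed by separation from the regioisomeric monoepoxide, gives the 6,7-monoepoxide F5. BF3·OEt2 at −78 °C effects the classical epoxy-allylsilane cyclisation to the monocyclic hydroxy ester F6. mCPBA epoxidises the trisubstituted side-chain alkene in preference to the exocyclic methylene to give the epoxy alcohol F7 (both epoxide epimers). Camphorsulfonic acid then opens the epoxide at its tertiary carbon (7-endo) to rejoin the route at 25, accompanied by its C3′ epimer; both converge at ketone 32.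

Step 20. While the catechol is being unmasked, acid may promote a background ring closure without facial control, or conjugate addition to and oligomerisation of the vinyl ketone. The fallback stores the enone as its hydrochloride during deprotection. It sets out from 32. Anhydrous HCl in dioxane at 0 °C removes both acetals and adds to the enone to give the β-chloro ketone F8. One equivalent of Et3N at −20 °C (E1cB elimination) then releases 33 just before the chiral catalyst is added.

**Further compounds**

F1 | step 21 | 4-[3-{2-[(3R,5aR,6S,7S,9aR)-3-hydroxy-2,2,5a,7-tetramethyldecahydro-1-benzoxepin-6-yl]ethyl}-5,6-bis(methoxymethoxy)-2,4-dimethylphenyl]-4-methylpentane-1,3-diol | COCOc1c(C)c(CC[C@H]2[C@@H](C)CC[C@H]3OC(C)(C)[C@H](O)CC[C@@]32C)c(C)c(C(C)(C)C(O)CCO)c1OCOC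
F2 | step 21 | 1-(4-methylbenzenesulfonate) of F1 | COCOc1c(C)c(CC[C@H]2[C@@H](C)CC[C@H]3OC(C)(C)[C@H](O)CC[C@@]32C)c(C)c(C(C)(C)C(O)CCOS(=O)(=O)c4ccc(C)cc4)c1OCOC
F3 | step 21 | catechol obtained from F2 by removal of both methoxymethyl groups | Cc1c(CC[C@H]2[C@@H](C)CC[C@H]3OC(C)(C)[C@H](O)CC[C@@]32C)c(C)c(C(C)(C)C(O)CCOS(=O)(=O)c4ccc(C)cc4)c(O)c1O
F4 | step 21 | analogue of 34 with carbinols in place of the C3 and C3′ ketones (10S epimer) | CC1=C(CC[C@H]2[C@@H](C)CC[C@H]3OC(C)(C)[C@H](O)CC[C@@]32C)[C@]2(C)CCC(O)C(C)(C)C2=C(O)C1=O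
F5 | step 13 | methyl (2Z)-5-[(2R,3R)-3-methyl-3-(4-methylpent-3-en-1-yl)oxiran-2-yl]-3-[(trimethylsilyl)methyl]pent-2-enoate | COC(=O)/C=C(\C[Si](C)(C)C)CC[C@H]1O[C@]1(C)CCC=C(C)C
F6 | step 13 | methyl (1S,2R,3R)-3-hydroxy-2-methyl-6-methylidene-2-(4-methylpent-3-en-1-yl)cyclohexane-1-carboxylate | COC(=O)[C@H]1C(=C)CC[C@@H](O)[C@]1(C)CCC=C(C)C
F7 | step 13 | methyl (1S,2R,3R)-2-[2-(3,3-dimethyloxiran-2-yl)ethyl]-3-hydroxy-2-methyl-6-methylidenecyclohexane-1-carboxylate (both oxirane epimers) | COC(=O)[C@H]1C(=C)CC[C@@H](O)[C@]1(C)CCC1OC1(C)C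
F8 | step 20 | 1-chloro-4-[3-{2-[(5aR,6S,7S,9aR)-2,2,5a,7-tetramethyl-3-oxodecahydro-1-benzoxepin-6-yl]ethyl}-5,6-dihydroxy-2,4-dimethylphenyl]-4-methylpentan-3-one | Cc1c(CC[C@H]2[C@@H](C)CC[C@H]3OC(C)(C)C(=O)CC[C@@]32C)c(C)c(C(C)(C)C(=O)CCCl)c(O)c1O
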